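## Structural features

The target is a bicyclic enol acetal. Ring A is a cyclohex-2-en-1-one (C1 carbonyl, C2=C3, quaternary C4, methylene C5, C6). It is fused along C3–C4 to a 1,3-dioxolane (ring B) whose CH2 joins the enol oxygen O3 to the tertiary oxygen O4.

C4 carries O4 and the (2S)-1-(3,4,5-trimethoxyphenyl)propan-2-yl chain, so the quaternary carbinol C4 (R) stands directly next to the side-chain stereocentre C7 (S). The third stereocentre, C6 (R, allyl), is separated from C4 by C5, and its allyl group is trans to the side chain.

The fragile groups are:
- the vinylogous ester locked in a formaldehyde acetal, which aqueous acid or alkoxide exchange at C3 would open;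
- the epimerisable C6–H;
- the terminal alkene;
- the electron-rich trimethoxyarene, which free formaldehyde-type cations would alkylate.

The real difficulty is twofold. The fully substituted, oxygenated C4 must be made in one absolute configuration beside C7. The ring oxygens O1 and O3 must also be told apart so that the acetal closes on O3 only.

C6 is a lesser problem. Ring B holds O4 pseudo-equatorial and the side chain pseudo-axial, so the trans (6R) isomer avoids a 1,3-diaxial contact and should be the thermodynamic one.

The plan rests on C5. This carbon bears only hydrogen and is flanked by the carbinol carbon C4 and the ketone α-carbon C6. The C5–C6 bond can therefore be made by a ketone enolate at C6 attacking the terminal carbon of an epoxide whose other carbon is C4. This closes ring A and leaves the C4 oxygen in place with the configuration of an earlier asymmetric epoxidation.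

## Logic of the disconnections

**21 ⇒ 20.** No skeletal bond is cut; only the configuration at C6 is released. C6–H is α to the ketone, and with ring B in place the trans arrangement is the relaxed one. This removes C6 from every earlier stereochemical question. The forward step must enolise C6 reversibly with a base that cannot exchange the alkoxy group on C3.

**20 ⇒ 18 (through 19).** The O3–CH2 bond of ring B is cut and O3 returns to a methyl enol ether. With the CH2 still attached to O4, the acetal closes intramolecularly and only O3 is within reach. O1 and C2 of the dione cannot compete, and no external formaldehyde electrophile meets the dione or the arene. The gain is a monocyclic compound with differentiated ring oxygens. The forward step must hydrolyse the enol ether while the methoxymethyl group survives, then exchange methanol for O3 under dry, mild acid.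

**18 ⇒ 17.** The O4–CH2 bond is cut. The tertiary hydroxyl is the only free OH in 17, so the acetal carbon can be attached without a selectivity problem. This exposes the direct product of the ring-forming step. The forward step must alkylate a hindered tertiary alcohol without generating the C6 enolate.

**17 ⇒ 15 (through 16).** The ring bond C5–C6 is cut, and C4–O4 becomes one bond of an epoxide whose other carbon is C5. The cut turns ring A into an acyclic chain and moves the C4 stereocentre into a 2,2-disubstituted epoxide. One ring and the C6 stereocentre disappear. The forward step needs the C6 enolate to attack C5 (not C4, and not through oxygen), and needs an (E)-enol ether so that C1 and C4 are cis.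

**15 ⇒ 14.** The C3–OCH3 bond is cut, leaving an ynone. The alkyne fixes the oxidation level of C1–C3 and makes C3 the only site for methanol, so the oxygen pattern is regiodefined. The forward step must leave the epoxide alone and let the enol ether settle as (E).

**14 ⇒ 10 + 12 (through 13); 12 ⇒ 11.** The C1–C2 bond is cut between acetylide and acyl carbon. This convergent cut separates the epoxide fragment from the five-carbon chain, and it brings in the terminal alkene only after the epoxidation. 12 is cut at its C–N bond to 11. The forward step needs clean mono-acylation and no attack of the organolithium on the epoxide.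

**10 ⇒ 9 ⇒ 8.** The C2≡C3 bond is cut to an aldehyde at C3, and the aldehyde is traced back to a primary alcohol. That alcohol is the handle the epoxidation needs. Oxidation and basic homologation must not open the epoxide; C4 is quaternary and cannot epimerise.

**8 ⇒ 7.** The two C–O bonds of the epoxide are cut, leaving a 2-substituted allylic alcohol. The quaternary stereocentre disappears. The tartrate must dominate over the neighbouring C7 centre, and the epoxide must survive the titanium alkoxide.

**7 ⇒ 5 (through 6).** The exocyclic C4=C5 bond is cut and the hydroxymethyl carbon returns to an aldehyde. α-Methylenation places C5 on the carbon that later receives C6. The forward step must avoid double-bond migration toward C7.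

**5 ⇒ 4 ⇒ 3.** After a redox adjustment, the C7–CH3 bond is cut, leaving an achiral (E)-enoate. The one stereocentre that has no neighbour to lean on is assigned to a catalytic conjugate addition. It needs high face selectivity and must outrun γ-deprotonation.

**3 ⇒ 1 + 2.** The C=C bond is cut into two terminal alkenes, both commercial. The forward step needs (E)-selectivity and no migration of the allyl double bond.

## Other disconnections considered

Alternative 1: The cut removes the ring B bonds O3–C3 and O4–CH2 and leaves the symmetrical para-quinol A1. In the forward direction a chiral phosphoric acid would join the tertiary hydroxyl of A1 to formaldehyde A2 and steer the hemiformal oxygen onto one of the two enone β-carbons, giving the cis-fused dioxolane A3.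
- In its favour: A1 should be only a few steps from simple aromatic material by oxidative dearomatisation. The acetal carbon is tethered to O4 before the second C–O bond forms, so the acetal regiochemistry is as secure as in the chosen plan and is reached in fewer steps. On this point the alternative is the better one.
- Against it here: in A3 the acetal oxygen sits on a saturated C3 and the remaining enone is C5=C6. C6 must still be allylated with reduction of that enone, and C2–C3 must be dehydrogenated. The β-alkoxy ketone in between can lose O3 by β-elimination once it is enolised toward C2, and the hemiformal addition is itself reversible. The two enone faces of A1 are diastereotopic because of C7, so the catalyst must override substrate bias.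
- Comparison: on structure the alternative reaches the bicyclic acetal faster but without C2=C3. On mechanism both plans fix the acetal by an intramolecular oxygen transfer (equal), but the chosen plan sets C4 by an irreversible, reagent-controlled epoxidation. On step economy the alternative is ahead up to A3 and spends that lead on oxidation-state corrections.

Alternative 2: The cut is C4–C5 together with the O4–C1 acyl bond, so ring A is opened to a γ-butyrolactone. In the forward direction a chiral triazolium carbene would turn the enal A5 into a homoenolate. This adds through C5 to the ketone of the racemic α-ketoester A4 while the centre next to that ketone equilibrates, and lactonisation gives A6.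
- In its favour: it is convergent. It creates C4 and resolves C7 in one catalytic operation, and C6 arrives with the enal. In stereocentre economy it is better than the chosen plan, which spends separate steps on C7 and C4.
- Against it here: homoenolate formation is best supported for β-aryl enals, not for an α-branched, β-unsubstituted one. A β-alkyl α-ketoester racemises far more slowly than the β-halo esters on which such dynamic resolutions rest. A6 also lacks C2: the ester must become an acetyl group and ring A must close by an intramolecular Claisen-type acyl transfer, which delivers the free hydroxy-dione A7. A7 then needs an intermolecular methylenation in which O1, O3 and C2 compete, the ambiguity the chosen route avoids.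
- Comparison: on structure the alternative builds the carbinol more directly. On mechanism its key step has weaker support for these partners than an enolate–epoxide alkylation. On step economy the two are comparable, the alternative ahead before ring A and behind after it.

Alternative 3: The cut takes out C1 as carbon monoxide, breaking C1–C2 and C1–C6 and leaving the iodoalkene A8, in which ring B already exists. In the forward direction zerovalent palladium would add oxidatively into the C–I bond of A8. Insertion of carbon monoxide A9, six-membered exo acylpalladation of the pendant vinyl group and β-hydride elimination would give the exo-methylene enone A10. Conjugate addition of a vinyl copper reagent would then make the allyl group and set C6 on protonation.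
- In its favour: ring B is present before ring A is made, so the acetal question never arises late; this is the best of the four plans on that point. Two C–C bonds form in one step. Cyclic acylpalladation has direct precedent, which the ring closure of the chosen plan lacks. The end game is shorter.
- Against it here: A8 needs an enantiopure tertiary carbinol bearing allyl, the branched side chain and an alkenyl group, and no method as dependable as the Sharpless epoxidation is at hand for it. The iodoalkene geometry must also be controlled. A10 is a cross-conjugated exo-methylene ketone, open to palladium hydride migration of the double bond into the ring and to self-addition.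
- Comparison: the two plans are equal in the ring they close and in leaving C6 to thermodynamic control. The alternative is better in mechanistic precedent and in the timing of the acetal. It is worse in access to C4 and in the stability of its key-step product. Step count should be similar once A8 must be made enantiopure.

Key step: step 11

Remarks on the chemistry (assumptions):
- The antipode of the bisphosphine in step 2 that delivers methyl to the Si face of the β-carbon is taken to be (S)-Tol-BINAP; if the sense is the reverse, the (R)-ligand is used and nothing else changes.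
- The key step is taken to give both C6 epimers; 17, 18, 19 and 20 are carried as epimer mixtures, their SMILES carry no descriptor at C6, and step 14 sets C6.
- Elemicin, methyl acrylate and pent-4-enoyl chloride are taken as commercial.

Step 1
Reactants: 1 elemicin (5-allyl-1,2,3-trimethoxybenzene); 2 methyl acrylate
Product: 3 methyl (2E)-4-(3,4,5-trimethoxyphenyl)but-2-enoate
Conditions: second-generation Hoveyda–Grubbs catalyst RuCl2(H2IMes)(=CH-C6H4-2-O-i-Pr) (2 mol %), 2 (4 equiv), 1,4-benzoquinone (10 mol %), CH2Cl2, 40 °C
Reagents that add atoms: none
Why: Olefin cross-metathesis of an allylarene with an excess of an electron-poor acrylate should give the cross product as the (E)-enoate, since the acrylate homodimerises slowly; benzoquinone suppresses ruthenium hydride migration of the allyl double bond.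

Step 2
Reactants: 3 methyl (2E)-4-(3,4,5-trimethoxyphenyl)but-2-enoate
Product: 4 methyl (3S)-3-methyl-4-(3,4,5-trimethoxyphenyl)butanoate
Conditions: MeMgBr (3 equiv), CuI (2 mol %), (S)-Tol-BINAP [(S)-2,2′-bis(di-p-tolylphosphanyl)-1,1′-binaphthyl] (3 mol %), t-BuOMe, −20 °C; aq. NH4Cl
Reagents that add atoms: methylmagnesium bromide, C[Mg]Br
Why: Copper-catalysed asymmetric conjugate addition of a Grignard reagent to an (E)-enoate; the chiral bisphosphine–copper complex should deliver methyl to the Si face of the β-carbon, which sets the (S) centre that becomes C7. The low temperature and the low basicity of the cuprate should outrun deprotonation at the benzylic γ-position.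

Step 3
Reactants: 4 methyl (3S)-3-methyl-4-(3,4,5-trimethoxyphenyl)butanoate
Product: 5 (3S)-3-methyl-4-(3,4,5-trimethoxyphenyl)butanal
Conditions: i-Bu2AlH (1.1 equiv), CH2Cl2, −78 °C; aq. potassium sodium tartrate
Reagents that add atoms: none
Why: Partial reduction of a methyl ester with one equivalent of i-Bu2AlH at −78 °C stops at the aluminium hemiacetal, which releases the aldehyde on work-up; the β-stereocentre is not enolisable.

Step 4
Reactants: 5 (3S)-3-methyl-4-(3,4,5-trimethoxyphenyl)butanal
Product: 7 (3S)-3-methyl-2-methylidene-4-(3,4,5-trimethoxyphenyl)butan-1-ol, via 2-methylidene aldehyde 6 (not isolated)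
Conditions: aq. CH2O (37 %, 1.1 equiv), pyrrolidine (10 mol %), propanoic acid (10 mol %), i-PrOH, 45 °C; then MeOH, CeCl3·7H2O, NaBH4, 0 °C
Reagents that add atoms: formaldehyde, C=O
Why: Organocatalytic α-methylenation (Mannich condensation through the pyrrolidine enamine, then loss of the amine) followed in the same flask by Luche 1,2-reduction, so that the polymerisable 2-substituted acrolein 6 is never isolated. The short, mild methylenation should not move the double bond toward the stereocentre.

Step 5
Reactants: 7 (3S)-3-methyl-2-methylidene-4-(3,4,5-trimethoxyphenyl)butan-1-ol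
Product: 8 [(2R)-2-[(2S)-1-(3,4,5-trimethoxyphenyl)propan-2-yl]oxiran-2-yl]methanol
Conditions: Ti(Oi-Pr)4 (10 mol %), D-(−)-diisopropyl tartrate (12 mol %), t-BuOOH (2 equiv, in decane), 4 Å molecular sieves, CH2Cl2, −20 °C
Reagents that add atoms: tert-butyl hydroperoxide, CC(C)(C)OO
Why: Sharpless asymmetric epoxidation of a primary 2-substituted allylic alcohol; the tartrate, not the neighbouring centre, selects the alkene face, and D-(−)-tartrate is the antipode that gives the (2R)-epoxy alcohol (the sense in which it gives (R)-2-methylglycidol from 2-methylprop-2-en-1-ol). Catalytic loading with sieves limits alkoxide opening of the 2,2-disubstituted epoxide.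

Step 6
Reactants: 8 [(2R)-2-[(2S)-1-(3,4,5-trimethoxyphenyl)propan-2-yl]oxiran-2-yl]methanol
Product: 9 (2S)-2-[(2S)-1-(3,4,5-trimethoxyphenyl)propan-2-yl]oxirane-2-carbaldehyde
Conditions: Dess–Martin periodinane (1.3 equiv), pyridine (3 equiv), CH2Cl2, 0 °C → rt
Reagents that add atoms: none
Why: Dess–Martin oxidation under pyridine buffer converts the primary alcohol into the aldehyde without opening the epoxide; the α-carbon is quaternary and cannot epimerise (the descriptor changes only because the CIP ranking changes).

Step 7
Reactants: 9 (2S)-2-[(2S)-1-(3,4,5-trimethoxyphenyl)propan-2-yl]oxirane-2-carbaldehyde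
Product: 10 (2R)-2-ethynyl-2-[(2S)-1-(3,4,5-trimethoxyphenyl)propan-2-yl]oxirane
Conditions: dimethyl (1-diazo-2-oxopropyl)phosphonate (1.3 equiv), K2CO3 (2 equiv), MeOH, 0 °C → rt
Reagents that add atoms: dimethyl (1-diazo-2-oxopropyl)phosphonate, CC(=O)C(=[N+]=[N-])P(=O)(OC)OC
Why: Ohira–Bestmann (Seyferth–Gilbert) homologation: methanolysis of the reagent gives the diazomethylphosphonate anion, which adds to the aldehyde, and loss of phosphate and N2 with a 1,2-shift gives the terminal alkyne. The carbonate/methanol medium should leave the hindered epoxide and C4 untouched.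

Step 8
Reactants: 11 pent-4-enoyl chloride
Product: 12 N-methoxy-N-methylpent-4-enamide
Conditions: MeNHOMe·HCl (1.1 equiv), Et3N (2.2 equiv), CH2Cl2, 0 °C → rt
Reagents that add atoms: N,O-dimethylhydroxylamine hydrochloride, CNOC.Cl
Why: Acylation of N,O-dimethylhydroxylamine by an acid chloride (Weinreb amide formation); the terminal alkene is inert.

Step 9
Reactants: 10 (2R)-2-ethynyl-2-[(2S)-1-(3,4,5-trimethoxyphenyl)propan-2-yl]oxirane; 12 N-methoxy-N-methylpent-4-enamide
Product: 14 1-[(2R)-2-[(2S)-1-(3,4,5-trimethoxyphenyl)propan-2-yl]oxiran-2-yl]hept-6-en-1-yn-3-one, via lithium acetylide 13 (not isolated)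
Conditions: n-BuLi (1.05 equiv), THF, −78 °C; then 12 (1.2 equiv), −78 → 0 °C; aq. NH4Cl
Reagents that add atoms: none
Why: Weinreb ketone synthesis: the acetylide adds to the amide to give a chelated tetrahedral lithium adduct that collapses to the ynone only on work-up, so no tertiary alcohol forms. At −78 °C n-BuLi deprotonates the alkyne much faster than it opens the epoxide.

Step 10
Reactants: 14 1-[(2R)-2-[(2S)-1-(3,4,5-trimethoxyphenyl)propan-2-yl]oxiran-2-yl]hept-6-en-1-yn-3-one
Product: 15 (1E)-1-methoxy-1-[(2S)-2-[(2S)-1-(3,4,5-trimethoxyphenyl)propan-2-yl]oxiran-2-yl]hepta-1,6-dien-3-one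
Conditions: MeOH, K2CO3 (0.2 equiv), 0 °C → rt
Reagents that add atoms: methanol, CO
Why: Base-catalysed oxa-Michael addition of methanol to the ynone puts the methoxy group on C3 only. Under these reversible conditions the adduct should settle as the (E)-isomer, with the methoxy group beside H-2 and the bulky C4 substituent cis to the acyl carbon, which is the geometry the ring closure needs.

Step 11
Reactants: 15 (1E)-1-methoxy-1-[(2S)-2-[(2S)-1-(3,4,5-trimethoxyphenyl)propan-2-yl]oxiran-2-yl]hepta-1,6-dien-3-one
Product: 17 (4R)-4-hydroxy-3-methoxy-6-(prop-2-en-1-yl)-4-[(2S)-1-(3,4,5-trimethoxyphenyl)propan-2-yl]cyclohex-2-en-1-one (both C6 epimers), via lithium dienolate 16 (not isolated)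
Conditions: LiN(SiMe3)2 (1.2 equiv), THF, −78 °C, then 0 °C → rt; aq. NH4Cl
Reagents that add atoms: none
Why: LiN(SiMe3)2 removes an α′ proton at C6, the only acidic C–H because C4 is quaternary and offers no γ-proton, to give the cross-conjugated dienolate 16. On warming, C6 attacks the epoxide methylene C5 from the side opposite the C5–O bond (SN2), forming C5–C6 and freeing the tertiary alkoxide on C4. The closest known reaction type is the intramolecular C-alkylation of ketone and nitrile enolates by tethered epoxides at the less substituted carbon (Stork-type epoxide cyclisation), combined with α′-alkylation of vinylogous ester enolates (Stork–Danheiser). Ring A closes in a six-membered, epoxide-endo mode with both epoxide carbons in the ring, a 6-(enolendo)-exo-tet closure with respect to the breaking C5–O bond. The exo alternative would need backside attack at the fully substituted C4 to make a five-membered ring and is sterically excluded. The step needs carbon rather than oxygen alkylation, which the tight lithium ion pair in THF should favour. It also needs the (E)-enol ether, which holds C1 and C4 cis so that C6 can reach C5. C4 is not touched and keeps the configuration of step 5 (S becomes R only through the CIP ranking), whereas the new centre C6 forms without reliable control, because neither enolate geometry nor face of approach is fixed, and is left for step 14.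

Step 12
Reactants: 17 (4R)-4-hydroxy-3-methoxy-6-(prop-2-en-1-yl)-4-[(2S)-1-(3,4,5-trimethoxyphenyl)propan-2-yl]cyclohex-2-en-1-one (both C6 epimers)
Product: 18 (4R)-3-methoxy-4-(methoxymethoxy)-6-(prop-2-en-1-yl)-4-[(2S)-1-(3,4,5-trimethoxyphenyl)propan-2-yl]cyclohex-2-en-1-one (both C6 epimers)
Conditions: MeOCH2Cl (5 equiv), i-Pr2NEt (8 equiv), Bu4NI (0.1 equiv), ClCH2CH2Cl, 50 °C
Reagents that add atoms: chloromethyl methyl ether, COCCl
Why: O-alkylation of the tertiary alcohol with chloromethyl methyl ether under amine base and iodide catalysis; the amine does not enolise the ketone, so only O4 reacts. This puts the future acetal carbon on O4 before the second ring oxygen is unmasked.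

Step 13
Reactants: 18 (4R)-3-methoxy-4-(methoxymethoxy)-6-(prop-2-en-1-yl)-4-[(2S)-1-(3,4,5-trimethoxyphenyl)propan-2-yl]cyclohex-2-en-1-one (both C6 epimers)
Product: 20 (7aR)-6-(prop-2-en-1-yl)-7a-[(2S)-1-(3,4,5-trimethoxyphenyl)propan-2-yl]-7,7a-dihydro-1,3-benzodioxol-5(6H)-one (both C6 epimers), via methoxymethyl ether dione 19 (not isolated)
Conditions: p-TsOH·H2O (0.2 equiv), H2O (2 equiv), THF, rt; then toluene, 5 Å molecular sieves, 60 °C
Reagents that add atoms: water, O
Why: Mild aqueous acid hydrolyses the vinylogous methyl ester to the 1,3-dione 19 while the formaldehyde acetal survives. On drying and warming, the enolic oxygen on C3 displaces methanol from the neighbouring methoxymethyl group in a five-membered intramolecular transacetalisation, the known route from a methoxymethyl ether and an adjacent hydroxyl to a methylene acetal. Only O3 can reach the acetal carbon, so O1, C2 and the arene stay out and no external formaldehyde electrophile is present.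

Step 14
Reactants: 20 (7aR)-6-(prop-2-en-1-yl)-7a-[(2S)-1-(3,4,5-trimethoxyphenyl)propan-2-yl]-7,7a-dihydro-1,3-benzodioxol-5(6H)-one (both C6 epimers)
Product: 21 (6R,7aR)-6-(prop-2-en-1-yl)-7a-[(2S)-1-(3,4,5-trimethoxyphenyl)propan-2-yl]-7,7a-dihydro-1,3-benzodioxol-5(6H)-one (CNP0108174.2)
Conditions: DBU (0.3 equiv), toluene, 40 °C
Reagents that add atoms: none
Why: Base-mediated epimerisation through the C6 enolate with a non-nucleophilic amidine, which cannot exchange the alkoxy group on C3. Ring B holds O4 pseudo-equatorial and the side chain pseudo-axial, so the allyl group should settle pseudo-equatorial, trans to the side chain (6R).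

## Compound list

1 | elemicin (5-allyl-1,2,3-trimethoxybenzene) | C=CCc1cc(OC)c(OC)c(OC)c1 | starting material
2 | methyl acrylate | C=CC(=O)OC | starting material
3 | methyl (2E)-4-(3,4,5-trimethoxyphenyl)but-2-enoate | COC(=O)/C=C/Cc1cc(OC)c(OC)c(OC)c1 | intermediate
4 | methyl (3S)-3-methyl-4-(3,4,5-trimethoxyphenyl)butanoate | COC(=O)C[C@@H](C)Cc1cc(OC)c(OC)c(OC)c1 | intermediate
5 | (3S)-3-methyl-4-(3,4,5-trimethoxyphenyl)butanal | O=CC[C@@H](C)Cc1cc(OC)c(OC)c(OC)c1 | intermediate
6 | (3S)-3-methyl-2-methylidene-4-(3,4,5-trimethoxyphenyl)butanal | O=CC(=C)[C@@H](C)Cc1cc(OC)c(OC)c(OC)c1 | intermediate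
7 | (3S)-3-methyl-2-methylidene-4-(3,4,5-trimethoxyphenyl)butan-1-ol | OCC(=C)[C@@H](C)Cc1cc(OC)c(OC)c(OC)c1 | intermediate
8 | [(2R)-2-[(2S)-1-(3,4,5-trimethoxyphenyl)propan-2-yl]oxiran-2-yl]methanol | OC[C@@]1(CO1)[C@@H](C)Cc1cc(OC)c(OC)c(OC)c1 | intermediate
9 | (2S)-2-[(2S)-1-(3,4,5-trimethoxyphenyl)propan-2-yl]oxirane-2-carbaldehyde | O=C[C@@]1(CO1)[C@@H](C)Cc1cc(OC)c(OC)c(OC)c1 | intermediate
10 | (2R)-2-ethynyl-2-[(2S)-1-(3,4,5-trimethoxyphenyl)propan-2-yl]oxirane | C#C[C@@]1(CO1)[C@@H](C)Cc1cc(OC)c(OC)c(OC)c1 | intermediate
11 | pent-4-enoyl chloride | C=CCCC(Cl)=O | starting material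
12 | N-methoxy-N-methylpent-4-enamide | C=CCCC(=O)N(C)OC | intermediate
13 | lithium acetylide of 10, lithium {(2R)-2-[(2S)-1-(3,4,5-trimethoxyphenyl)propan-2-yl]oxiran-2-yl}ethynide | [Li]C#C[C@@]1(CO1)[C@@H](C)Cc1cc(OC)c(OC)c(OC)c1 | intermediate
14 | 1-[(2R)-2-[(2S)-1-(3,4,5-trimethoxyphenyl)propan-2-yl]oxiran-2-yl]hept-6-en-1-yn-3-one | C=CCCC(=O)C#C[C@@]1(CO1)[C@@H](C)Cc1cc(OC)c(OC)c(OC)c1 | intermediate
15 | (1E)-1-methoxy-1-[(2S)-2-[(2S)-1-(3,4,5-trimethoxyphenyl)propan-2-yl]oxiran-2-yl]hepta-1,6-dien-3-one | C=CCCC(=O)/C=C(/OC)[C@@]1(CO1)[C@@H](C)Cc1cc(OC)c(OC)c(OC)c1 | intermediate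
16 | lithium (1E)-1-methoxy-1-[(2S)-2-[(2S)-1-(3,4,5-trimethoxyphenyl)propan-2-yl]oxiran-2-yl]hepta-1,3,6-trien-3-olate (enolate geometry open) | C=CCC=C(O[Li])/C=C(/OC)[C@@]1(CO1)[C@@H](C)Cc1cc(OC)c(OC)c(OC)c1 | intermediate
17 | (4R)-4-hydroxy-3-methoxy-6-(prop-2-en-1-yl)-4-[(2S)-1-(3,4,5-trimethoxyphenyl)propan-2-yl]cyclohex-2-en-1-one (both C6 epimers) | C=CCC1C[C@@](O)([C@@H](C)Cc2cc(OC)c(OC)c(OC)c2)C(OC)=CC1=O | intermediate
18 | (4R)-3-methoxy-4-(methoxymethoxy)-6-(prop-2-en-1-yl)-4-[(2S)-1-(3,4,5-trimethoxyphenyl)propan-2-yl]cyclohex-2-en-1-one (both C6 epimers) | C=CCC1C[C@@](OCOC)([C@@H](C)Cc2cc(OC)c(OC)c(OC)c2)C(OC)=CC1=O | intermediate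
19 | (4R)-4-(methoxymethoxy)-6-(prop-2-en-1-yl)-4-[(2S)-1-(3,4,5-trimethoxyphenyl)propan-2-yl]cyclohexane-1,3-dione (both C6 epimers) | C=CCC1C[C@@](OCOC)([C@@H](C)Cc2cc(OC)c(OC)c(OC)c2)C(=O)CC1=O | intermediate
20 | (7aR)-6-(prop-2-en-1-yl)-7a-[(2S)-1-(3,4,5-trimethoxyphenyl)propan-2-yl]-7,7a-dihydro-1,3-benzodioxol-5(6H)-one (both C6 epimers) | C=CCC1C[C@]2([C@@H](C)Cc3cc(OC)c(OC)c(OC)c3)OCOC2=CC1=O | intermediate
21 | (6R,7aR)-6-(prop-2-en-1-yl)-7a-[(2S)-1-(3,4,5-trimethoxyphenyl)propan-2-yl]-7,7a-dihydro-1,3-benzodioxol-5(6H)-one | C=CC[C@@H]1C[C@]2([C@@H](C)Cc3cc(OC)c(OC)c(OC)c3)OCOC2=CC1=O | target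

## Step count and least certain steps

Total: 14 steps. Longest linear sequence: 13 steps (steps 1–7 and 9–14, from 1); step 8 is the single side-branch step.

**Step 11 (key step).** The most likely failure is ring closure through oxygen instead of carbon. The dienolate oxygen can reach C5 in the plane of the π system, whereas C6 has to tilt its π lobe onto the C5–O axis through a tether holding three sp2 atoms. This six-membered epoxide-endo closure has not been tested. Alternatively no closure may occur, because lithium enolates are sluggish toward unactivated epoxides, and slow base-induced isomerisation of the epoxide would then take over. The fallback changes the electrophile. It sets out from 15, which LiI/AcOH in THF opens at C5 to the tertiary iodohydrin F1. Me3SiCl/imidazole caps the hydroxyl as the silyl ether F2. KN(SiMe3)2 in THF closes ring A by intramolecular α′-alkylation of the primary iodide to the silyl-protected cyclohexenone F3. K2CO3 in MeOH removes the silyl group and the route is rejoined at 17.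

**Step 13.** The most likely failure is ionisation of the methoxymethyl group toward the free tertiary alcohol before O3 can capture the acetal carbon. The formaldehyde equivalent set loose would then attack C2 of the dione. Incomplete hydrolysis of the hindered enol ether with so little water is the second risk. The fallback gives up the internal acetal transfer. It sets out from 17, which 1 M HCl in THF hydrolyses to the hydroxy-dione F4. The dianion of F4 (NaH, 2.1 equiv, DMF, 0 °C) is methylenated with BrCH2Cl: the alkoxide is the stronger nucleophile, and the neighbouring enolate oxygen closes the five-membered ring. The route is rejoined at 20.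

**Step 10.** The likely failures are anti addition of methanol without later equilibration, which leaves the (Z)-enol ether that cannot cyclise, and slow methoxide opening of the epoxide. The fallback changes the heteroatom nucleophile. It sets out from 14: pyrrolidine in CH2Cl2 at 0 °C should add to give the (E)-enaminone F5, the usual geometry of amine–ynone adducts. LiN(i-Pr)2 in THF effects the same α′-enolate/epoxide closure to the hydroxy enaminone F6. MeOCH2Cl/i-Pr2NEt gives its methoxymethyl ether F7. 2 M HCl in THF at 40 °C hydrolyses the vinylogous amide to 19, which closes to 20 as in the second stage of step 13.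

**Step 2.** The likely failures are deprotonation at the doubly activated (allylic and benzylic) γ-position by the Grignard reagent, with migration of the double bond into conjugation with the arene, and an unselective background addition. The fallback replaces catalyst control by auxiliary control. It sets out from 1: cross-metathesis with commercial 4-benzyl-3-(prop-2-enoyl)-1,3-oxazolidin-2-one (whichever enantiomer leads to the 3S adduct) gives the N-enoyl oxazolidinone F8. MeMgBr with CuBr·SMe2 (0.3 equiv) in THF at −40 °C adds methyl to the chelated s-cis enoyl unit on the face away from the benzyl group (the Si face of the β-carbon), giving the adduct F9. NaOMe (catalytic) in MeOH releases the ester, and the route is rejoined at 4.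

## Further compounds

F1 | step 11 | (1E)-1-[(2R,3S)-2-hydroxy-1-iodo-3-methyl-4-(3,4,5-trimethoxyphenyl)butan-2-yl]-1-methoxyhepta-1,6-dien-3-one | C=CCCC(=O)/C=C(/OC)[C@@](O)(CI)[C@@H](C)Cc1cc(OC)c(OC)c(OC)c1
F2 | step 11 | (1E)-1-[(2R,3S)-1-iodo-3-methyl-4-(3,4,5-trimethoxyphenyl)-2-[(trimethylsilyl)oxy]butan-2-yl]-1-methoxyhepta-1,6-dien-3-one | C=CCCC(=O)/C=C(/OC)[C@@](O[Si](C)(C)C)(CI)[C@@H](C)Cc1cc(OC)c(OC)c(OC)c1
F3 | step 11 | (4R)-3-methoxy-6-(prop-2-en-1-yl)-4-[(2S)-1-(3,4,5-trimethoxyphenyl)propan-2-yl]-4-[(trimethylsilyl)oxy]cyclohex-2-en-1-one (both C6 epimers) | C=CCC1C[C@@](O[Si](C)(C)C)([C@@H](C)Cc2cc(OC)c(OC)c(OC)c2)C(OC)=CC1=O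
F4 | step 13 | (4R)-4-hydroxy-6-(prop-2-en-1-yl)-4-[(2S)-1-(3,4,5-trimethoxyphenyl)propan-2-yl]cyclohexane-1,3-dione (both C6 epimers) | C=CCC1C[C@@](O)([C@@H](C)Cc2cc(OC)c(OC)c(OC)c2)C(=O)CC1=O
F5 | step 10 | (1E)-1-[(2R)-2-[(2S)-1-(3,4,5-trimethoxyphenyl)propan-2-yl]oxiran-2-yl]-1-(pyrrolidin-1-yl)hepta-1,6-dien-3-one | C=CCCC(=O)/C=C(/N1CCCC1)[C@@]1(CO1)[C@@H](C)Cc1cc(OC)c(OC)c(OC)c1
F6 | step 10 | (4R)-4-hydroxy-6-(prop-2-en-1-yl)-3-(pyrrolidin-1-yl)-4-[(2S)-1-(3,4,5-trimethoxyphenyl)propan-2-yl]cyclohex-2-en-1-one (both C6 epimers) | C=CCC1C[C@@](O)([C@@H](C)Cc2cc(OC)c(OC)c(OC)c2)C(N3CCCC3)=CC1=O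
F7 | step 10 | (4R)-4-(methoxymethoxy)-6-(prop-2-en-1-yl)-3-(pyrrolidin-1-yl)-4-[(2S)-1-(3,4,5-trimethoxyphenyl)propan-2-yl]cyclohex-2-en-1-one (both C6 epimers) | C=CCC1C[C@@](OCOC)([C@@H](C)Cc2cc(OC)c(OC)c(OC)c2)C(N3CCCC3)=CC1=O
F8 | step 2 | 4-benzyl-3-[(2E)-4-(3,4,5-trimethoxyphenyl)but-2-enoyl]-1,3-oxazolidin-2-one (one enantiomer; auxiliary drawn without its configuration here and in F9) | O=C(/C=C/Cc1cc(OC)c(OC)c(OC)c1)N1C(Cc2ccccc2)COC1=O
F9 | step 2 | 4-benzyl-3-[(3S)-3-methyl-4-(3,4,5-trimethoxyphenyl)butanoyl]-1,3-oxazolidin-2-one | O=C(C[C@@H](C)Cc1cc(OC)c(OC)c(OC)c1)N1C(Cc2ccccc2)COC1=O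
A1 | alternative 1 | 4-hydroxy-4-[(2S)-1-(3,4,5-trimethoxyphenyl)propan-2-yl]cyclohexa-2,5-dien-1-one | O=C1C=CC(O)(C=C1)[C@@H](C)Cc1cc(OC)c(OC)c(OC)c1
A2 | alternative 1 | formaldehyde | C=O
A3 | alternative 1 | cis-7a-[(2S)-1-(3,4,5-trimethoxyphenyl)propan-2-yl]-3a,4-dihydro-1,3-benzodioxol-5(7aH)-one | O=C1C=C[C@]2([C@@H](C)Cc3cc(OC)c(OC)c(OC)c3)OCO[C@@H]2C1
A4 | alternative 2 | ethyl 3-methyl-2-oxo-4-(3,4,5-trimethoxyphenyl)butanoate (racemic) | CCOC(=O)C(=O)C(C)Cc1cc(OC)c(OC)c(OC)c1
A5 | alternative 2 | 2-methylidenepent-4-enal | C=CCC(=C)C=O
A6 | alternative 2 | ethyl 4-allyl-5-oxo-2-[(2S)-1-(3,4,5-trimethoxyphenyl)propan-2-yl]tetrahydrofuran-2-carboxylate | O=C1O[C@@](C(=O)OCC)([C@@H](C)Cc2cc(OC)c(OC)c(OC)c2)C[C@H]1CC=C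
A7 | alternative 2 | (4R)-4-hydroxy-6-(prop-2-en-1-yl)-4-[(2S)-1-(3,4,5-trimethoxyphenyl)propan-2-yl]cyclohexane-1,3-dione | C=CCC1C[C@@](O)([C@@H](C)Cc2cc(OC)c(OC)c(OC)c2)C(=O)CC1=O
A8 | alternative 3 | (4R,5E)-5-(iodomethylidene)-4-(prop-2-en-1-yl)-4-[(2S)-1-(3,4,5-trimethoxyphenyl)propan-2-yl]-1,3-dioxolane | I/C=C1/OCO[C@]1(CC=C)[C@@H](C)Cc1cc(OC)c(OC)c(OC)c1
A9 | alternative 3 | carbon monoxide | [C-]#[O+]
A10 | alternative 3 | (7aR)-6-methylidene-7a-[(2S)-1-(3,4,5-trimethoxyphenyl)propan-2-yl]-7,7a-dihydro-1,3-benzodioxol-5(6H)-one | C=C1C[C@]2([C@@H](C)Cc3cc(OC)c(OC)c(OC)c3)OCOC2=CC1=O
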